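Both aromatic rings (ring A with the methoxy group, ring B with three hydroxy groups) are traced back to a chiral, purely aliphatic core: the methine carbon, the two ring carbons bonded to it and, in each ring, the adjacent hydroxy-bearing carbon on the side away from prenyl are C1 to C5 of 3-isobutylglutaric acid, so desymmetrising the anhydride sets the stereocentre. The key step converts a bis(5-prenyl-2-pyranone), 4-methoxy on the ring A arm and 4-hydroxy on the ring B arm, into both arenes at once: methoxide opens each lactone and each methylene beside the methine closes onto its ester carbonyl. Protection, twofold directed acetylation and deprotection complete the target.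

Key step: step 9

Assumption: quinidine is taken to deliver the (S)-configured mono-allyl ester in the anhydride opening; should the sense prove opposite, quinine is used instead and nothing else changes.

Step 1
Reactants: 1 3-isobutylglutaric anhydride (4-(2-methylpropyl)oxane-2,6-dione)
Product: 2 (3S)-5-methyl-3-[2-oxo-2-(prop-2-enyloxy)ethyl]hexanoic acid (mono-allyl ester of 3-isobutylglutaric acid)
Conditions: quinidine (1.1 equiv), allyl alcohol (3 equiv), PhMe, −55 °C; dilute HCl wash (quinidine recovered)
Reagents that add atoms: allyl alcohol, C=CCO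
Why: Alkaloid-mediated enantioselective alcoholysis of a prochiral cyclic anhydride, in which quinidine acts as a chiral general base and directs allyl alcohol to one of the two enantiotopic carbonyl groups, should set the only stereocentre as (S) (the free acid arm later becomes the ring A arm); the enantiomeric purity can be raised by crystallising the 1-phenylethylammonium salt.

Step 2
Reactants: 3 methyl acetoacetate; 4 prenyl bromide (1-bromo-3-methylbut-2-ene)
Product: 5 methyl 7-methyl-3-oxooct-6-enoate
Conditions: LiN(iPr)2 (2.1 equiv), THF, 0 °C; then 4, 0 °C to rt; NH4Cl (aq)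
Reagents that add atoms: none
Why: γ-Alkylation of the acetoacetate dianion, whose more basic terminal carbanion should react selectively with the allylic bromide by SN2 substitution.

Step 3
Reactants: 2 (3S)-5-methyl-3-[2-oxo-2-(prop-2-enyloxy)ethyl]hexanoic acid; 5 methyl 7-methyl-3-oxooct-6-enoate
Product: 7 1-methyl 9-prop-2-enyl (7S)-4-(3-methylbut-2-enyl)-7-(2-methylpropyl)-3,5-dioxononanedioate (C4 epimers/enol forms), via acyl imidazolide 6 (not isolated)
Conditions: 2, 1,1'-carbonyldiimidazole (CDI), THF, rt; then added at −78 °C to the dianion of 5 (3 equiv, LiN(iPr)2, THF, 0 °C); AcOH quench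
Reagents that add atoms: none
Why: Crossed Claisen C-acylation of the β-keto ester dianion at its γ-carbon by the acyl imidazolide, which at −78 °C is far more electrophilic than the allyl ester; excess dianion absorbs the acidic product and the released imidazole, and the new C4 centre is an enolising position that becomes sp2 in step 4.

Step 4
Reactants: 7 1-methyl 9-prop-2-enyl (7S)-4-(3-methylbut-2-enyl)-7-(2-methylpropyl)-3,5-dioxononanedioate
Product: 8 prop-2-enyl (3S)-3-{[4-hydroxy-5-(3-methylbut-2-enyl)-2-oxo-2H-pyran-6-yl]methyl}-5-methylhexanoate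
Conditions: DBU, PhMe, rt to 60 °C; cold dilute HCl work-up
Reagents that add atoms: none
Why: Base-mediated lactonisation of a 3,5-dioxo ester, in which the enol oxygen of the C5 ketone acylates the methyl ester; ionisation of the resulting 4-hydroxy-2-pyranone by DBU should make this closure irreversible and selective over attack on the remote allyl ester.

Step 5
Reactants: 8 prop-2-enyl (3S)-3-{[4-hydroxy-5-(3-methylbut-2-enyl)-2-oxo-2H-pyran-6-yl]methyl}-5-methylhexanoate
Product: 9 prop-2-enyl (3S)-3-{[4-methoxy-5-(3-methylbut-2-enyl)-2-oxo-2H-pyran-6-yl]methyl}-5-methylhexanoate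
Conditions: Me2SO4, K2CO3, acetone, reflux
Reagents that add atoms: dimethyl sulfate, COS(=O)(=O)OC
Why: O-Alkylation of the vinylogous acid with a hard methylating agent under carbonate conditions should give the 4-methoxy-2-pyranone as the main regioisomer, any 2-methoxy-4-pyranone being removed by chromatography.

Step 6
Reactants: 9 prop-2-enyl (3S)-3-{[4-methoxy-5-(3-methylbut-2-enyl)-2-oxo-2H-pyran-6-yl]methyl}-5-methylhexanoate
Product: 10 (3S)-3-{[4-methoxy-5-(3-methylbut-2-enyl)-2-oxo-2H-pyran-6-yl]methyl}-5-methylhexanoic acid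
Conditions: Pd(PPh3)4 (5 mol %), morpholine, THF, rt
Reagents that add atoms: none
Why: Tsuji–Trost-type deallylation through a π-allyl complex of zerovalent palladium, with morpholine as allyl acceptor, is neutral and should leave the methoxypyranone, the prenyl group and the stereocentre untouched.

Step 7
Reactants: 10 (3S)-3-{[4-methoxy-5-(3-methylbut-2-enyl)-2-oxo-2H-pyran-6-yl]methyl}-5-methylhexanoic acid; 5 methyl 7-methyl-3-oxooct-6-enoate
Product: 12 methyl (7S)-7-{[4-methoxy-5-(3-methylbut-2-enyl)-2-oxo-2H-pyran-6-yl]methyl}-9-methyl-4-(3-methylbut-2-enyl)-3,5-dioxodecanoate (C4 epimers/enol forms), via acyl imidazolide 11 (not isolated)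
Conditions: 10, CDI, THF, rt; then added at −78 °C to the dianion of 5 (3 equiv, LiN(iPr)2, THF, 0 °C); AcOH quench
Reagents that add atoms: none
Why: The same crossed Claisen γ-acylation of the dianion of 5 builds the ring B arm; the imidazolide should be consumed at −78 °C faster than the dianion deprotonates or attacks the methoxypyranone, and the excess of dianion covers whatever proton transfer does occur.

Step 8
Reactants: 12 methyl (7S)-7-{[4-methoxy-5-(3-methylbut-2-enyl)-2-oxo-2H-pyran-6-yl]methyl}-9-methyl-4-(3-methylbut-2-enyl)-3,5-dioxodecanoate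
Product: 13 4-hydroxy-6-{(2R)-2-{[4-methoxy-5-(3-methylbut-2-enyl)-2-oxo-2H-pyran-6-yl]methyl}-4-methylpentyl}-5-(3-methylbut-2-enyl)-2H-pyran-2-one
Conditions: DBU, PhMe, rt to 60 °C; cold dilute HCl work-up
Reagents that add atoms: none
Why: The lactonisation of step 4 is repeated on the second 3,5-dioxo ester and should give the free 4-hydroxy-2-pyranone, while the 4-methoxy-2-pyranone is inert to the non-nucleophilic amidine base.

Step 9
Reactants: 13 4-hydroxy-6-{(2R)-2-{[4-methoxy-5-(3-methylbut-2-enyl)-2-oxo-2H-pyran-6-yl]methyl}-4-methylpentyl}-5-(3-methylbut-2-enyl)-2H-pyran-2-one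
Product: 15 2-{(1R)-1-[2,6-dihydroxy-4-methoxy-3-(3-methylbut-2-enyl)phenyl]-3-methylbutyl}-4-(3-methylbut-2-enyl)benzene-1,3,5-triol, via ring-opened bis(keto ester) 14 (not isolated)
Conditions: NaOMe (10 equiv), degassed MeOH, sealed tube, 150 °C, short heating; poured cold into AcOH/NaOAc buffer
Reagents that add atoms: none
Why: Proposed new method: methoxide adds to each lactone carbonyl and opens the ring A arm to a (2E)-3-methoxy-5-oxo-2-enoate, whose ester stays cis to the ketone arm, and the ionised ring B arm to a 3,5-dioxo ester enolate; each ketone then enolises toward the methylene beside the methine, that carbon attacks the methyl ester, methoxide is lost and tautomerisation gives the arene. The closest known reaction types are the alkoxide-induced isomerisation of 4-methoxy-6-methyl-2-pyranone to 5-methoxyresorcinol and the Claisen cyclisation of 5-oxo esters to cyclohexane-1,3-diones, neither of which has been run twice in one operation on a branched substrate. Each of the two rings closes in the 6-(enolendo)-exo-trig mode. No stereocentre is formed, and the existing methine carbon has no acidic hydrogen and no leaving group until the arenes exist, so its configuration should be carried through unchanged. The step needs C-acylation at the less acidic methylene to win over O-relactonisation, which is secured because relactonisation is reversible and aromatisation is not, and it needs the methoxy/hydroxy difference to survive, which is secured because methoxide is the only alkoxide present and the ring B oxygen stays ionised and cannot be exchanged. Heating is kept short and the quench cold because the polyphenolate product could fragment by retro-Michael scission to a quinone methide and so racemise.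

Step 10
Reactants: 15 2-{(1R)-1-[2,6-dihydroxy-4-methoxy-3-(3-methylbut-2-enyl)phenyl]-3-methylbutyl}-4-(3-methylbut-2-enyl)benzene-1,3,5-triol
Product: 16 1-methoxy-3,5-bis(methoxymethoxy)-2-(3-methylbut-2-enyl)-4-{(1S)-3-methyl-1-[2,4,6-tris(methoxymethoxy)-3-(3-methylbut-2-enyl)phenyl]butyl}benzene (same spatial arrangement as 15; the descriptor changes because OCH2OCH3 now outranks OCH3)
Conditions: NaH, MOMCl, DMF, 0 °C to rt
Reagents that add atoms: chloromethyl methyl ether, COCCl
Why: Williamson-type O-alkylation of the five phenoxides with the hard electrophile MOMCl in a dipolar aprotic solvent should favour O- over C-alkylation and removes every acidic hydrogen before the metalation, while cold aprotic conditions avoid fragmentation of the polyphenolate.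

Step 11
Reactants: 16 1-methoxy-3,5-bis(methoxymethoxy)-2-(3-methylbut-2-enyl)-4-{(1S)-3-methyl-1-[2,4,6-tris(methoxymethoxy)-3-(3-methylbut-2-enyl)phenyl]butyl}benzene
Product: 18 1-{3-[(1S)-1-[3-acetyl-2,4,6-tris(methoxymethoxy)-5-(3-methylbut-2-enyl)phenyl]-3-methylbutyl]-6-methoxy-2,4-bis(methoxymethoxy)-5-(3-methylbut-2-enyl)phenyl}ethanone, via dilithio arene 17 (not isolated)
Conditions: s-BuLi, TMEDA, THF, −78 °C; then MeC(O)N(OMe)Me, −78 to 0 °C; NH4Cl (aq)
Reagents that add atoms: N-methoxy-N-methylacetamide, CC(=O)N(C)OC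
Why: Twofold directed ortho-metalation, in which the single aromatic hydrogen of each ring lies between two oxygen directing groups and should be removed kinetically at −78 °C in preference to the crowded benzylic and allylic hydrogens, followed by acylation with the N-methoxy-N-methylamide, whose chelated tetrahedral intermediate prevents over-addition.

Step 12
Reactants: 18 1-{3-[(1S)-1-[3-acetyl-2,4,6-tris(methoxymethoxy)-5-(3-methylbut-2-enyl)phenyl]-3-methylbutyl]-6-methoxy-2,4-bis(methoxymethoxy)-5-(3-methylbut-2-enyl)phenyl}ethanone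
Product: 19 1-{3-[(1R)-1-[3-acetyl-2,4,6-trihydroxy-5-(3-methylbut-2-enyl)phenyl]-3-methylbutyl]-2,4-dihydroxy-6-methoxy-5-(3-methylbut-2-enyl)phenyl}ethanone (target)
Conditions: 3 M HCl (aq), MeOH, rt to 40 °C
Reagents that add atoms: none
Why: Acid-catalysed acetal exchange with methanol should remove all five MOM groups under conditions mild enough to spare the prenyl groups (no chroman formation) and the diarylmethine, whose rings are now deactivated by the acetyl groups.

Compound list
1 | 3-isobutylglutaric anhydride (4-(2-methylpropyl)oxane-2,6-dione) | CC(C)CC1CC(=O)OC(=O)C1 | starting material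
2 | (3S)-5-methyl-3-[2-oxo-2-(prop-2-enyloxy)ethyl]hexanoic acid | CC(C)C[C@@H](CC(=O)O)CC(=O)OCC=C | intermediate
3 | methyl acetoacetate | COC(=O)CC(C)=O | starting material
4 | prenyl bromide (1-bromo-3-methylbut-2-ene) | CC(C)=CCBr | starting material
5 | methyl 7-methyl-3-oxooct-6-enoate | COC(=O)CC(=O)CCC=C(C)C | intermediate
6 | prop-2-enyl (3S)-3-[2-(imidazol-1-yl)-2-oxoethyl]-5-methylhexanoate | CC(C)C[C@@H](CC(=O)n1ccnc1)CC(=O)OCC=C | intermediate
7 | 1-methyl 9-prop-2-enyl (7S)-4-(3-methylbut-2-enyl)-7-(2-methylpropyl)-3,5-dioxononanedioate (C4 epimers/enol forms) | CC(C)C[C@@H](CC(=O)C(CC=C(C)C)C(=O)CC(=O)OC)CC(=O)OCC=C | intermediate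
8 | prop-2-enyl (3S)-3-{[4-hydroxy-5-(3-methylbut-2-enyl)-2-oxo-2H-pyran-6-yl]methyl}-5-methylhexanoate | CC(C)C[C@@H](CC1=C(CC=C(C)C)C(O)=CC(=O)O1)CC(=O)OCC=C | intermediate
9 | prop-2-enyl (3S)-3-{[4-methoxy-5-(3-methylbut-2-enyl)-2-oxo-2H-pyran-6-yl]methyl}-5-methylhexanoate | CC(C)C[C@@H](CC1=C(CC=C(C)C)C(OC)=CC(=O)O1)CC(=O)OCC=C | intermediate
10 | (3S)-3-{[4-methoxy-5-(3-methylbut-2-enyl)-2-oxo-2H-pyran-6-yl]methyl}-5-methylhexanoic acid | CC(C)C[C@@H](CC1=C(CC=C(C)C)C(OC)=CC(=O)O1)CC(=O)O | intermediate
11 | 6-{(2S)-2-[2-(imidazol-1-yl)-2-oxoethyl]-4-methylpentyl}-4-methoxy-5-(3-methylbut-2-enyl)-2H-pyran-2-one | CC(C)C[C@@H](CC1=C(CC=C(C)C)C(OC)=CC(=O)O1)CC(=O)n1ccnc1 | intermediate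
12 | methyl (7S)-7-{[4-methoxy-5-(3-methylbut-2-enyl)-2-oxo-2H-pyran-6-yl]methyl}-9-methyl-4-(3-methylbut-2-enyl)-3,5-dioxodecanoate (C4 epimers/enol forms) | CC(C)C[C@@H](CC1=C(CC=C(C)C)C(OC)=CC(=O)O1)CC(=O)C(CC=C(C)C)C(=O)CC(=O)OC | intermediate
13 | 4-hydroxy-6-{(2R)-2-{[4-methoxy-5-(3-methylbut-2-enyl)-2-oxo-2H-pyran-6-yl]methyl}-4-methylpentyl}-5-(3-methylbut-2-enyl)-2H-pyran-2-one | CC(C)C[C@@H](CC1=C(CC=C(C)C)C(OC)=CC(=O)O1)CC1=C(CC=C(C)C)C(O)=CC(=O)O1 | intermediate
14 | dimethyl (2E,7S)-3-methoxy-4,10-bis(3-methylbut-2-enyl)-7-(2-methylpropyl)-5,9,11-trioxotridec-2-enedioate (C4 and C10 epimers/enol forms; drawn neutral, present as sodium enolates) | CC(C)C[C@@H](CC(=O)C(CC=C(C)C)/C(OC)=C\C(=O)OC)CC(=O)C(CC=C(C)C)C(=O)CC(=O)OC | intermediate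
15 | 2-{(1R)-1-[2,6-dihydroxy-4-methoxy-3-(3-methylbut-2-enyl)phenyl]-3-methylbutyl}-4-(3-methylbut-2-enyl)benzene-1,3,5-triol | COc1cc(O)c([C@H](CC(C)C)c2c(O)cc(O)c(CC=C(C)C)c2O)c(O)c1CC=C(C)C | intermediate
16 | 1-methoxy-3,5-bis(methoxymethoxy)-2-(3-methylbut-2-enyl)-4-{(1S)-3-methyl-1-[2,4,6-tris(methoxymethoxy)-3-(3-methylbut-2-enyl)phenyl]butyl}benzene | COc1cc(OCOC)c([C@H](CC(C)C)c2c(OCOC)cc(OCOC)c(CC=C(C)C)c2OCOC)c(OCOC)c1CC=C(C)C | intermediate
17 | dilithio derivative of 16, lithium on the ring A carbon between OMe and OMOM and on the ring B carbon between two OMOM groups | COc1c([Li])c(OCOC)c([C@H](CC(C)C)c2c(OCOC)c([Li])c(OCOC)c(CC=C(C)C)c2OCOC)c(OCOC)c1CC=C(C)C | intermediate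
18 | 1-{3-[(1S)-1-[3-acetyl-2,4,6-tris(methoxymethoxy)-5-(3-methylbut-2-enyl)phenyl]-3-methylbutyl]-6-methoxy-2,4-bis(methoxymethoxy)-5-(3-methylbut-2-enyl)phenyl}ethanone | COc1c(C(C)=O)c(OCOC)c([C@H](CC(C)C)c2c(OCOC)c(C(C)=O)c(OCOC)c(CC=C(C)C)c2OCOC)c(OCOC)c1CC=C(C)C | intermediate
19 | 1-{3-[(1R)-1-[3-acetyl-2,4,6-trihydroxy-5-(3-methylbut-2-enyl)phenyl]-3-methylbutyl]-2,4-dihydroxy-6-methoxy-5-(3-methylbut-2-enyl)phenyl}ethanone | COc1c(CC=C(C)C)c(O)c([C@H](CC(C)C)c2c(O)c(CC=C(C)C)c(O)c(C(C)=O)c2O)c(O)c1C(C)=O | target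

Total step count: 12. Longest linear sequence: 11 steps (1 to 19 through steps 1 and 3 to 12); step 2 supplies fragment 5, which is used twice.

Steps most likely to fail

Step 9. The ionised ring B arm may open and close much more slowly than the ring A arm. Prolonged heating would then bring retro-Claisen cleavage of the open arms and retro-Michael fragmentation of the polyphenolate, with loss of material and of enantiomeric purity.
Fallback (known chemistry; sets out from 4 and commercial 2,4,6-trihydroxyacetophenone, comes back at 19): C-prenylation of 2,4,6-trihydroxyacetophenone with 4 (KOH, water, 0 °C) should give 1-[2,4,6-trihydroxy-3-(3-methylbut-2-enyl)phenyl]ethanone F1, the ring B unit. For the ring A unit, F1 is protected at its two less hindered hydroxy groups (MOMCl, iPr2NEt, CH2Cl2) to give 1-[2-hydroxy-4,6-bis(methoxymethoxy)-3-(3-methylbut-2-enyl)phenyl]ethanone F2. The remaining chelated hydroxy group between acetyl and prenyl is methylated (MeI, K2CO3, DMF) to give 1-[2-methoxy-4,6-bis(methoxymethoxy)-3-(3-methylbut-2-enyl)phenyl]ethanone F3, and dilute HCl in MeOH gives 1-[4,6-dihydroxy-2-methoxy-3-(3-methylbut-2-enyl)phenyl]ethanone F4. Condensation of F4 at its only free ring carbon with 3-methylbutanal and sodium 4-methylbenzenesulfinate (aqueous formic acid) gives the racemic sulfone 1-[2,4-dihydroxy-6-methoxy-5-(3-methylbut-2-enyl)-3-{3-methyl-1-[(4-methylphenyl)sulfonyl]butyl}phenyl]ethanone F5. Aqueous NaHCO3 then releases the ortho-quinone methide from F5 in the presence of F1 and a bifunctional cinchona squaramide catalyst. Enantioselective conjugate addition of F1 through its only free ring carbon should give 19, with chromatography on a chiral phase as a safeguard for enantiomeric purity.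

Step 11. Proton transfer from the enolisable amide to the crowded aryllithium centres may compete with acyl transfer, returning protonated arene and leaving the twofold substitution incomplete.
Fallback (sets out from 16, comes back at 18): the dilithio arene 17 is trapped with acetaldehyde, whose carbonyl addition should outrun enolisation, to give 1-{3-[(1S)-1-[3-(1-hydroxyethyl)-2,4,6-tris(methoxymethoxy)-5-(3-methylbut-2-enyl)phenyl]-3-methylbutyl]-6-methoxy-2,4-bis(methoxymethoxy)-5-(3-methylbut-2-enyl)phenyl}ethanol F6 as a mixture of carbinol epimers. Dess–Martin oxidation (NaHCO3, CH2Cl2) then converts both carbinols into the ketones of 18.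

Step 7. Proton transfer from the acidic 6-methylene of the methoxypyranone to the dianion, followed by self-condensation of the pyranone anion with the imidazolide, may consume both partners before the desired acylation.
Fallback (sets out from 10 and 5, comes back at 12): 10 is converted under neutral conditions with 1-chloro-N,N,2-trimethylprop-1-en-1-amine (CH2Cl2, 0 °C) into (3S)-3-{[4-methoxy-5-(3-methylbut-2-enyl)-2-oxo-2H-pyran-6-yl]methyl}-5-methylhexanoyl chloride F7. Separately, 5 is silylated (Me3SiCl, Et3N) to methyl 7-methyl-3-(trimethylsilyloxy)octa-2,6-dienoate F8 and then (LiN(iPr)2, Me3SiCl, −78 °C) to 1-methoxy-7-methyl-1,3-bis(trimethylsilyloxy)octa-1,3,6-triene F9. F7 and F9 combine in CH2Cl2 (−78 °C to rt) by γ-selective acylation of the bis(silyl) dienol ether, and aqueous work-up should give 12 without exposing the pyranone to any strong base.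

Further compounds
F1 | step 9 | 1-[2,4,6-trihydroxy-3-(3-methylbut-2-enyl)phenyl]ethanone | CC(=O)c1c(O)cc(O)c(CC=C(C)C)c1O
F2 | step 9 | 1-[2-hydroxy-4,6-bis(methoxymethoxy)-3-(3-methylbut-2-enyl)phenyl]ethanone | CC(=O)c1c(O)c(CC=C(C)C)c(OCOC)cc1OCOC
F3 | step 9 | 1-[2-methoxy-4,6-bis(methoxymethoxy)-3-(3-methylbut-2-enyl)phenyl]ethanone | CC(=O)c1c(OC)c(CC=C(C)C)c(OCOC)cc1OCOC
F4 | step 9 | 1-[4,6-dihydroxy-2-methoxy-3-(3-methylbut-2-enyl)phenyl]ethanone | CC(=O)c1c(OC)c(CC=C(C)C)c(O)cc1O
F5 | step 9 | 1-[2,4-dihydroxy-6-methoxy-5-(3-methylbut-2-enyl)-3-{3-methyl-1-[(4-methylphenyl)sulfonyl]butyl}phenyl]ethanone (racemic) | CC(=O)c1c(OC)c(CC=C(C)C)c(O)c(C(CC(C)C)S(=O)(=O)c2ccc(C)cc2)c1O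
F6 | step 11 | 1-{3-[(1S)-1-[3-(1-hydroxyethyl)-2,4,6-tris(methoxymethoxy)-5-(3-methylbut-2-enyl)phenyl]-3-methylbutyl]-6-methoxy-2,4-bis(methoxymethoxy)-5-(3-methylbut-2-enyl)phenyl}ethanol (carbinol epimers) | COc1c(C(C)O)c(OCOC)c([C@H](CC(C)C)c2c(OCOC)c(C(C)O)c(OCOC)c(CC=C(C)C)c2OCOC)c(OCOC)c1CC=C(C)C
F7 | step 7 | (3S)-3-{[4-methoxy-5-(3-methylbut-2-enyl)-2-oxo-2H-pyran-6-yl]methyl}-5-methylhexanoyl chloride | CC(C)C[C@@H](CC1=C(CC=C(C)C)C(OC)=CC(=O)O1)CC(=O)Cl
F8 | step 7 | methyl 7-methyl-3-(trimethylsilyloxy)octa-2,6-dienoate | COC(=O)C=C(O[Si](C)(C)C)CCC=C(C)C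
F9 | step 7 | 1-methoxy-7-methyl-1,3-bis(trimethylsilyloxy)octa-1,3,6-triene | COC(O[Si](C)(C)C)=CC(O[Si](C)(C)C)=CCC=C(C)C
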